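**Plan**

- Ring numbering used throughout: C1 (ketone), C2 (CH2OH), C3, C4, C5 (quaternary), C6 (enol-ester arm), C7 (acetonyl arm).
- Retrosynthesis: remove first the senecioate C–O bond, the C2–CH2OH bond, the C7–acetonyl bond and the side-chain C–OH bond, then cut the ring bonds C1–C2 and C6–C7.
- Feature: the ring then falls into the five-carbon run C2–C3–C4–C5–C6, which with quaternary C5 at its midpoint is a vinylcyclopropane (three-membered ring C4/C5/C6, vinyl C3=C2), and the two-carbon piece C7–C1, the two carbons of ethoxyacetylene with oxygen already on C1.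
- Forward: geraniol → diazoacetate → cyclopropane-fused γ-lactone → vinylcyclopropane; a Rh(I) (5+2) cycloaddition opens the three-membered ring and closes the seven-membered ring, the only ring of the target; the arms follow, the enol ester last but one.
- Stereochemistry: C5 and C6 come from the enantioselective Rh(II) cyclopropanation of the E-alkene (methyl cis to CH2O) and pass through the cycloaddition with retention at C6; C7 comes from allylation anti to the C6 substituent; the two E-alkenes come from selenoxide syn-elimination and Takai olefination.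

Key step: step 7

Assumption: Rh2(5R-MEPY)4 is taken to give the (1R,5S,6R)-lactone 5, by analogy with its sense of induction for simple allylic diazoacetates; if the sense proves opposite, the 5S catalyst is used instead.

**Route**

Step 1
Reactants: 1 geraniol; 2 bromoacetyl bromide
Product: 3 (2E)-3,7-dimethylocta-2,6-dien-1-yl bromoacetate
Conditions: NaHCO3, MeCN, 0 °C
Reagents that add atoms: none
Why: O-acylation of the primary allylic alcohol by the acid bromide under bicarbonate buffering, which leaves the E-alkene that later fixes the C5/C6 relationship untouched.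

Step 2
Reactants: 3 (2E)-3,7-dimethylocta-2,6-dien-1-yl bromoacetate
Product: 4 (2E)-3,7-dimethylocta-2,6-dien-1-yl diazoacetate
Conditions: TsNHNHTs, DBU, THF, 0 °C
Reagents that add atoms: N,N'-ditosylhydrazine, Cc1ccc(cc1)S(=O)(=O)NNS(=O)(=O)c1ccc(C)cc1
Why: N-alkylation of the bis-sulfonyl hydrazine by the bromoacetate followed by twofold base-induced sulfinate elimination is a standard diazoacetate synthesis and is mild enough for an allylic ester.

Step 3
Reactants: 4 (2E)-3,7-dimethylocta-2,6-dien-1-yl diazoacetate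
Product: 5 (1R,5S,6R)-6-methyl-6-(4-methylpent-3-en-1-yl)-3-oxabicyclo[3.1.0]hexan-2-one
Conditions: Rh2(5R-MEPY)4 (1 mol %), CH2Cl2, reflux, slow addition of 4
Reagents that add atoms: none
Why: Chiral dirhodium(II) carboxamidate-catalysed intramolecular cyclopropanation of an allylic diazoacetate, in which the carbene adds stereospecifically to the proximal E-alkene (methyl and CH2O therefore cis), the lactone tether forces cis fusion and the ligand sphere selects the alkene face, so that the future C4, C5 and C6 are set together.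

Step 4
Reactants: 5 (1R,5S,6R)-6-methyl-6-(4-methylpent-3-en-1-yl)-3-oxabicyclo[3.1.0]hexan-2-one
Product: 6 (1R,5S,6R)-6-methyl-6-(4-methylpent-3-en-1-yl)-3-oxabicyclo[3.1.0]hexan-2-ol (anomer mixture)
Conditions: DIBAL-H, CH2Cl2, −78 °C
Reagents that add atoms: none
Why: Partial reduction of a γ-lactone to the lactol by DIBAL-H at low temperature stops at the tetrahedral aluminate and touches no stereocentre.

Step 5
Reactants: 6 (1R,5S,6R)-6-methyl-6-(4-methylpent-3-en-1-yl)-3-oxabicyclo[3.1.0]hexan-2-ol
Product: 7 [(1S,2S,3R)-3-ethenyl-2-methyl-2-(4-methylpent-3-en-1-yl)cyclopropyl]methanol (vinyl, methyl and CH2OH all cis)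
Conditions: Ph3PCH3Br, KHMDS, THF, 0 °C → rt
Reagents that add atoms: methyltriphenylphosphonium bromide, C[P+](c1ccccc1)(c1ccccc1)c1ccccc1.[Br-]
Why: Wittig methylenation of the hydroxy aldehyde in equilibrium with the lactol, with excess ylide to cover the free hydroxyl, should outrun base-induced epimerisation so that vinyl and CH2OH stay cis.

Step 6
Reactants: 7 [(1S,2S,3R)-3-ethenyl-2-methyl-2-(4-methylpent-3-en-1-yl)cyclopropyl]methanol
Product: 8 1-({[(1S,2S,3R)-3-ethenyl-2-methyl-2-(4-methylpent-3-en-1-yl)cyclopropyl]methoxy}methyl)-4-methoxybenzene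
Conditions: NaH, PMBCl, Bu4NI (cat.), DMF, 0 °C → rt
Reagents that add atoms: 4-methoxybenzyl chloride, COc1ccc(CCl)cc1
Why: Williamson etherification installs a PMB group that tolerates Rh(I), aqueous acid, LDA and selenium chemistry and can later be removed oxidatively beside a silyl ether.

Step 7
Reactants: 8 1-({[(1S,2S,3R)-3-ethenyl-2-methyl-2-(4-methylpent-3-en-1-yl)cyclopropyl]methoxy}methyl)-4-methoxybenzene; 9 ethoxyacetylene
Product: 10 (6S,7S)-2-ethoxy-7-{[(4-methoxybenzyl)oxy]methyl}-6-methyl-6-(4-methylpent-3-en-1-yl)cyclohepta-1,4-diene (route numbering: OEt on C1, alkenes C7=C1 and C3=C4)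
Conditions: [Rh(CO)2Cl]2 (5 mol %), ClCH2CH2Cl, 60 °C, slow addition of 9 (3 equiv)
Reagents that add atoms: none
Why: Proposed new method: Rh(I) binds the vinyl group of 8 and inserts into the C4–C6 cyclopropane bond to give a rhodacyclohexene with a σ-bond to C6 and an η3-allyl over C2–C4, ethoxyacetylene inserts into the Rh–allyl bond so that C2 adds to the oxygen-bearing alkyne carbon (C1–C2), and C(sp3)–C(sp2) reductive elimination forms C6–C7. The closest known reaction type is the Rh(I)-catalysed intermolecular (5+2) cycloaddition of vinylcyclopropanes with alkynes, established for 1-alkoxy and 1-alkyl vinylcyclopropanes; a tetrasubstituted cyclopropane without a donor at C4 and an ynol ether partner go beyond it. The seven-membered ring closes by reductive elimination from the eight-membered rhodacycle, i.e. as a (5+2) cycloaddition joining the five-carbon unit C2–C6 to the two-carbon unit C7–C1. No stereocentre is created: C5 is untouched, C6 keeps its configuration because oxidative addition and reductive elimination at C6 both proceed with retention, and C4 becomes sp2. The step needs cleavage of C4–C6 and not C4–C5, which should be secured because the alternative would place rhodium on the quaternary carbon and because C4–C6 cleavage relieves the cis vinyl/CH2OPMB strain. It also needs the OEt-bearing carbon to bond to C2, which the polarisation of the ynol ether (the electrophilic C–O carbon accepts the migrating allyl terminus, rhodium stays on the nucleophilic CH terminus) and the small unsubstituted terminus facing the congested C6 should secure, while slow addition of 9 keeps alkyne oligomerisation behind the cycloaddition.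

Step 8
Reactants: 10 (6S,7S)-2-ethoxy-7-{[(4-methoxybenzyl)oxy]methyl}-6-methyl-6-(4-methylpent-3-en-1-yl)cyclohepta-1,4-diene
Product: 12 (5S,6S)-6-{[(4-methoxybenzyl)oxy]methyl}-5-methyl-5-(4-methylpent-3-en-1-yl)cyclohept-2-en-1-one, via cyclohept-3-enone 11 (not isolated)
Conditions: 1 M aq. HCl, THF, rt; then DBU (cat.), CH2Cl2, rt
Reagents that add atoms: water, O
Why: Enol ether hydrolysis followed by acid- and base-mediated migration of the C3=C4 alkene into conjugation is the seven-membered counterpart of the dihydroanisole-to-cyclohexenone conversion after a Birch reduction, and any unconjugated isomer left at equilibrium is separated and resubmitted.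

Step 9
Reactants: 12 (5S,6S)-6-{[(4-methoxybenzyl)oxy]methyl}-5-methyl-5-(4-methylpent-3-en-1-yl)cyclohept-2-en-1-one
Product: 13 (5S,6S)-2-(hydroxymethyl)-6-{[(4-methoxybenzyl)oxy]methyl}-5-methyl-5-(4-methylpent-3-en-1-yl)cyclohept-2-en-1-one
Conditions: 37 % aq. CH2O, DMAP, THF, rt
Reagents that add atoms: formaldehyde, C=O
Why: Morita–Baylis–Hillman hydroxymethylation of a cyclic enone under nucleophilic amine catalysis places the CH2OH group on C2 and regenerates the C2=C3 alkene without creating a stereocentre.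

Step 10
Reactants: 13 (5S,6S)-2-(hydroxymethyl)-6-{[(4-methoxybenzyl)oxy]methyl}-5-methyl-5-(4-methylpent-3-en-1-yl)cyclohept-2-en-1-one
Product: 14 (5S,6S)-2-{[(tert-butyldimethylsilyl)oxy]methyl}-6-{[(4-methoxybenzyl)oxy]methyl}-5-methyl-5-(4-methylpent-3-en-1-yl)cyclohept-2-en-1-one
Conditions: TBSCl, imidazole, CH2Cl2, 0 °C → rt
Reagents that add atoms: tert-butyldimethylsilyl chloride, CC(C)(C)[Si](C)(C)Cl
Why: Silylation masks the allylic alcohol so that the later oxidation addresses only the C6 carbinol and the copper coupling meets no free primary alcohol.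

Step 11
Reactants: 14 (5S,6S)-2-{[(tert-butyldimethylsilyl)oxy]methyl}-6-{[(4-methoxybenzyl)oxy]methyl}-5-methyl-5-(4-methylpent-3-en-1-yl)cyclohept-2-en-1-one
Product: 16 (5S,6S,7S)-2-{[(tert-butyldimethylsilyl)oxy]methyl}-6-{[(4-methoxybenzyl)oxy]methyl}-5-methyl-5-(4-methylpent-3-en-1-yl)-7-(prop-2-en-1-yl)cyclohept-2-en-1-one, via lithium enolate 15 (not isolated)
Conditions: LDA, THF, −78 °C; allyl bromide, DMPU, −78 → −30 °C
Reagents that add atoms: allyl bromide, C=CCBr
Why: Kinetic α'-deprotonation of the enone at C7 and SN2 allylation of the cross-conjugated enolate set the C7 stereocentre by approach of allyl bromide to the face opposite the neighbouring C6 CH2OPMB group (6,7-trans), which is also the more stable arrangement should C7 equilibrate.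

Step 12
Reactants: 16 (5S,6S,7S)-2-{[(tert-butyldimethylsilyl)oxy]methyl}-6-{[(4-methoxybenzyl)oxy]methyl}-5-methyl-5-(4-methylpent-3-en-1-yl)-7-(prop-2-en-1-yl)cyclohept-2-en-1-one
Product: 17 (5S,6S,7S)-2-{[(tert-butyldimethylsilyl)oxy]methyl}-6-{[(4-methoxybenzyl)oxy]methyl}-5-methyl-5-(4-methylpent-3-en-1-yl)-7-(2-oxopropyl)cyclohept-2-en-1-one
Conditions: PdCl2 (10 mol %), Cu(OAc)2, O2 (1 atm), DMA–H2O 7:1, rt
Reagents that add atoms: water, O
Why: Tsuji–Wacker oxidation converts the terminal allyl group into the methyl ketone with Markovnikov selectivity, while the trisubstituted and the conjugated alkene are inert to Pd(II) under these conditions.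

Step 13
Reactants: 17 (5S,6S,7S)-2-{[(tert-butyldimethylsilyl)oxy]methyl}-6-{[(4-methoxybenzyl)oxy]methyl}-5-methyl-5-(4-methylpent-3-en-1-yl)-7-(2-oxopropyl)cyclohept-2-en-1-one
Product: 20 (5S,6S,7S)-2-{[(tert-butyldimethylsilyl)oxy]methyl}-5-[(2E)-4-hydroxy-4-methylpent-2-en-1-yl]-6-{[(4-methoxybenzyl)oxy]methyl}-5-methyl-7-(2-oxopropyl)cyclohept-2-en-1-one, via hydroxy selenide 18 (not isolated), via selenoxide 19 (not isolated)
Conditions: N-(phenylseleno)phthalimide, H2O, CSA (cat.), CH2Cl2, rt; then NaIO4, NaHCO3, THF–H2O, rt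
Reagents that add atoms: water, O
Why: Markovnikov hydroxyselenation of the only electron-rich alkene puts OH on the tertiary carbon, and selenoxide syn-elimination can then only proceed toward the chain CH2, which should give the E-configured tertiary allylic alcohol.

Step 14
Reactants: 20 (5S,6S,7S)-2-{[(tert-butyldimethylsilyl)oxy]methyl}-5-[(2E)-4-hydroxy-4-methylpent-2-en-1-yl]-6-{[(4-methoxybenzyl)oxy]methyl}-5-methyl-7-(2-oxopropyl)cyclohept-2-en-1-one
Product: 21 (5S,6S,7S)-2-{[(tert-butyldimethylsilyl)oxy]methyl}-6-(hydroxymethyl)-5-[(2E)-4-hydroxy-4-methylpent-2-en-1-yl]-5-methyl-7-(2-oxopropyl)cyclohept-2-en-1-one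
Conditions: DDQ, CH2Cl2–pH 7 buffer, 0 °C
Reagents that add atoms: none
Why: Oxidative cleavage of the PMB ether by DDQ under buffered conditions leaves the silyl ether, the enone and the tertiary allylic alcohol untouched.

Step 15
Reactants: 21 (5S,6S,7S)-2-{[(tert-butyldimethylsilyl)oxy]methyl}-6-(hydroxymethyl)-5-[(2E)-4-hydroxy-4-methylpent-2-en-1-yl]-5-methyl-7-(2-oxopropyl)cyclohept-2-en-1-one
Product: 22 (5S,6S,7S)-2-{[(tert-butyldimethylsilyl)oxy]methyl}-6-formyl-5-[(2E)-4-hydroxy-4-methylpent-2-en-1-yl]-5-methyl-7-(2-oxopropyl)cyclohept-2-en-1-one (the C6 carbaldehyde)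
Conditions: Dess–Martin periodinane, NaHCO3, CH2Cl2, 0 °C → rt
Reagents that add atoms: none
Why: Dess–Martin oxidation of the single primary alcohol (the tertiary alcohol cannot react) under buffered, non-basic conditions should give the aldehyde without epimerising C6; it is used at once.

Step 16
Reactants: 22 (5S,6S,7S)-2-{[(tert-butyldimethylsilyl)oxy]methyl}-6-formyl-5-[(2E)-4-hydroxy-4-methylpent-2-en-1-yl]-5-methyl-7-(2-oxopropyl)cyclohept-2-en-1-one
Product: 23 (5S,6R,7S)-2-{[(tert-butyldimethylsilyl)oxy]methyl}-5-[(2E)-4-hydroxy-4-methylpent-2-en-1-yl]-6-[(E)-2-iodoethenyl]-5-methyl-7-(2-oxopropyl)cyclohept-2-en-1-one (same spatial arrangement at C6; the descriptor changes with the iodine)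
Conditions: CrCl2, CHI3, THF, 0 °C → rt
Reagents that add atoms: iodoform, IC(I)I
Why: Takai iodo-olefination is selective for aldehydes over ketones, is not basic and gives the E-vinyl iodide, especially from α-branched aldehydes.

Step 17
Reactants: 23 (5S,6R,7S)-2-{[(tert-butyldimethylsilyl)oxy]methyl}-5-[(2E)-4-hydroxy-4-methylpent-2-en-1-yl]-6-[(E)-2-iodoethenyl]-5-methyl-7-(2-oxopropyl)cyclohept-2-en-1-one; 24 3-methylbut-2-enoic acid
Product: 25 (E)-2-[(5S,6S,7S)-2-{[(tert-butyldimethylsilyl)oxy]methyl}-5-[(2E)-4-hydroxy-4-methylpent-2-en-1-yl]-5-methyl-1-oxo-7-(2-oxopropyl)cyclohept-2-en-6-yl]ethenyl 3-methylbut-2-enoate (route numbering)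
Conditions: CuI (20 mol %), 3,4,7,8-tetramethyl-1,10-phenanthroline, Cs2CO3, toluene, 70 °C
Reagents that add atoms: none
Why: Copper(I)-catalysed Ullmann-type C–O coupling of a vinyl iodide with a carboxylate proceeds with retention of alkene geometry, and the hindered tertiary alcohol does not compete.

Step 18
Reactants: 25 (E)-2-[(5S,6S,7S)-2-{[(tert-butyldimethylsilyl)oxy]methyl}-5-[(2E)-4-hydroxy-4-methylpent-2-en-1-yl]-5-methyl-1-oxo-7-(2-oxopropyl)cyclohept-2-en-6-yl]ethenyl 3-methylbut-2-enoate
Product: 26 (5S,6S,7S)-2-(hydroxymethyl)-5-[(2E)-4-hydroxy-4-methylpent-2-en-1-yl]-5-methyl-6-[(E)-2-(3-methylbut-2-enoyloxy)ethenyl]-7-(2-oxopropyl)cyclohept-2-en-1-one (CNP0351090.2)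
Conditions: HF·pyridine, pyridine, THF, 0 °C → rt
Reagents that add atoms: none
Why: Buffered fluoride desilylation of the primary allylic TBS ether is mild enough for the enol ester, the tertiary allylic alcohol and the 1,4-diketone.

**Compound list**

1 | geraniol | CC(C)=CCC/C(C)=C/CO | starting material
2 | bromoacetyl bromide | BrCC(Br)=O | starting material
3 | geranyl bromoacetate | CC(C)=CCC/C(C)=C/COC(=O)CBr | intermediate
4 | geranyl diazoacetate | CC(C)=CCC/C(C)=C/COC(=O)C=[N+]=[N-] | intermediate
5 | (1R,5S,6R)-6-methyl-6-(4-methylpent-3-en-1-yl)-3-oxabicyclo[3.1.0]hexan-2-one | O=C1[C@H]2[C@](C)(CCC=C(C)C)[C@H]2CO1 | intermediate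
6 | (1R,5S,6R)-6-methyl-6-(4-methylpent-3-en-1-yl)-3-oxabicyclo[3.1.0]hexan-2-ol, anomer mixture | OC1[C@H]2[C@](C)(CCC=C(C)C)[C@H]2CO1 | intermediate
7 | [(1S,2S,3R)-3-ethenyl-2-methyl-2-(4-methylpent-3-en-1-yl)cyclopropyl]methanol | C=C[C@H]1[C@](C)(CCC=C(C)C)[C@H]1CO | intermediate
8 | 4-methoxybenzyl ether of 7 (vinylcyclopropane for the key step) | C=C[C@H]1[C@](C)(CCC=C(C)C)[C@H]1COCc1ccc(OC)cc1 | intermediate
9 | ethoxyacetylene | CCOC#C | starting material
10 | (6S,7S)-2-ethoxy-7-{[(4-methoxybenzyl)oxy]methyl}-6-methyl-6-(4-methylpent-3-en-1-yl)cyclohepta-1,4-diene | C1=C(OCC)CC=C[C@](C)(CCC=C(C)C)[C@H]1COCc2ccc(OC)cc2 | intermediate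
11 | (5S,6S)-6-{[(4-methoxybenzyl)oxy]methyl}-5-methyl-5-(4-methylpent-3-en-1-yl)cyclohept-3-en-1-one | C1C(=O)CC=C[C@](C)(CCC=C(C)C)[C@H]1COCc2ccc(OC)cc2 | intermediate (not isolated)
12 | (5S,6S)-6-{[(4-methoxybenzyl)oxy]methyl}-5-methyl-5-(4-methylpent-3-en-1-yl)cyclohept-2-en-1-one | C1C(=O)C=CC[C@](C)(CCC=C(C)C)[C@H]1COCc2ccc(OC)cc2 | intermediate
13 | (5S,6S)-2-(hydroxymethyl) derivative of 12 | C1C(=O)C(CO)=CC[C@](C)(CCC=C(C)C)[C@H]1COCc2ccc(OC)cc2 | intermediate
14 | TBS ether of 13 | C1C(=O)C(CO[Si](C)(C)C(C)(C)C)=CC[C@](C)(CCC=C(C)C)[C@H]1COCc2ccc(OC)cc2 | intermediate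
15 | lithium enolate of 14 (C1–O–Li, C1=C7) | C1=C([O-])C(CO[Si](C)(C)C(C)(C)C)=CC[C@](C)(CCC=C(C)C)[C@H]1COCc2ccc(OC)cc2.[Li+] | intermediate (not isolated)
16 | (5S,6S,7S)-7-allyl derivative of 14 | C=CC[C@@H]1C(=O)C(CO[Si](C)(C)C(C)(C)C)=CC[C@](C)(CCC=C(C)C)[C@H]1COCc2ccc(OC)cc2 | intermediate
17 | (5S,6S,7S)-7-(2-oxopropyl) diketone | CC(=O)C[C@@H]1C(=O)C(CO[Si](C)(C)C(C)(C)C)=CC[C@](C)(CCC=C(C)C)[C@H]1COCc2ccc(OC)cc2 | intermediate
18 | hydroxy selenide of 17, side chain 4-hydroxy-4-methyl-3-(phenylselanyl)pentyl, epimers at C–Se | CC(=O)C[C@@H]1C(=O)C(CO[Si](C)(C)C(C)(C)C)=CC[C@](C)(CCC([Se]c3ccccc3)C(C)(C)O)[C@H]1COCc2ccc(OC)cc2 | intermediate (not isolated)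
19 | selenoxide of 18 | CC(=O)C[C@@H]1C(=O)C(CO[Si](C)(C)C(C)(C)C)=CC[C@](C)(CCC([Se](=O)c3ccccc3)C(C)(C)O)[C@H]1COCc2ccc(OC)cc2 | intermediate (not isolated)
20 | (5S,6S,7S)-tertiary allylic alcohol, side chain (2E)-4-hydroxy-4-methylpent-2-en-1-yl | CC(=O)C[C@@H]1C(=O)C(CO[Si](C)(C)C(C)(C)C)=CC[C@](C)(C/C=C/C(C)(C)O)[C@H]1COCc2ccc(OC)cc2 | intermediate
21 | (5S,6S,7S)-6-(hydroxymethyl) compound | CC(=O)C[C@@H]1C(=O)C(CO[Si](C)(C)C(C)(C)C)=CC[C@](C)(C/C=C/C(C)(C)O)[C@H]1CO | intermediate
22 | (5S,6S,7S)-C6 carbaldehyde | CC(=O)C[C@@H]1C(=O)C(CO[Si](C)(C)C(C)(C)C)=CC[C@](C)(C/C=C/C(C)(C)O)[C@H]1C=O | intermediate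
23 | (5S,6R,7S)-6-[(E)-2-iodoethenyl] compound | CC(=O)C[C@@H]1C(=O)C(CO[Si](C)(C)C(C)(C)C)=CC[C@](C)(C/C=C/C(C)(C)O)[C@H]1/C=C/I | intermediate
24 | 3-methylbut-2-enoic acid (senecioic acid) | CC(C)=CC(=O)O | starting material
25 | TBS ether of the target (E-enol senecioate) | CC(=O)C[C@@H]1C(=O)C(CO[Si](C)(C)C(C)(C)C)=CC[C@](C)(C/C=C/C(C)(C)O)[C@H]1/C=C/OC(=O)C=C(C)C | intermediate
26 | (5S,6S,7S)-2-(hydroxymethyl)-5-[(2E)-4-hydroxy-4-methylpent-2-en-1-yl]-5-methyl-6-[(E)-2-(3-methylbut-2-enoyloxy)ethenyl]-7-(2-oxopropyl)cyclohept-2-en-1-one | CC(=O)C[C@@H]1C(=O)C(CO)=CC[C@](C)(C/C=C/C(C)(C)O)[C@H]1/C=C/OC(=O)C=C(C)C | target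

**Step count**

Total steps: 18. Longest linear sequence: 18 steps, from geraniol 1.

**Steps most likely to fail**

Step 7 (key step). Insertion of Rh(I) into the C4–C6 bond of a cyclopropane with four substituents and no donor at C4 may be slower than rhodium-mediated oligomerisation of the ynol ether. The σ-alkyl rhodium at C6 may also undergo β-hydride elimination toward the CH2OPMB group, isomerising the substrate to an acyclic diene, and the alkyne may insert with the reverse orientation.

The fallback gives up the cyclopropane and builds the same cyclohept-3-enone by sigmatropic rearrangement and ring-closing metathesis, all known reaction types. It sets out from geraniol 1. Esterification with 3-[(4-methoxybenzyl)oxy]propanoic acid (DCC, DMAP) gives geranyl 3-[(4-methoxybenzyl)oxy]propanoate F1. An enantioselective Ireland–Claisen rearrangement follows, run through the Z(O)-boron enolate formed with a C2-symmetric 1,2-diphenylethylenediamine bis-sulfonamide bromoborane and a tertiary amine. Through the chair transition state it should give (2S,3S)-3-ethenyl-2-{[(4-methoxybenzyl)oxy]methyl}-3,7-dimethyloct-6-enoic acid F2. The E-alkene and the enolate geometry fix the relative configuration of the future C5 and C6 (methyl cis to CH2OPMB after ring closure), and the boron controller fixes the absolute one. Arndt–Eistert homologation passes through the diazoketone F3 (oxalyl chloride, then TMSCHN2). Silver benzoate-promoted Wolff rearrangement in the presence of N,O-dimethylhydroxylamine gives the Weinreb amide F4 with retention at C6. Allylmagnesium bromide then gives the allyl ketone F5. Ring-closing metathesis between the C5 vinyl group and the allyl ketone (second-generation ruthenium benzylidene catalyst, CH2Cl2, 40 °C) closes the seven-membered ring. The fallback comes back to the route at cyclohept-3-enone 11, which is conjugated to 12 as in the second half of step 8.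

Step 17. Under carbonate base and heat the 1,4-diketone may undergo intramolecular aldol condensation, and the centres at C6/C7 may epimerise, before the slow C–O coupling is complete; protodeiodination may compete.

The fallback replaces the halide coupling by an oxidative boron coupling and sets out from aldehyde 22. Boryl-olefination of the Takai type with (dichloromethyl)boronic acid pinacol ester, CrCl2 and LiI gives the (E)-alkenyl pinacol boronate F6. KHF2 converts it into the potassium (E)-alkenyltrifluoroborate F7. Copper(II)-catalysed Chan–Lam-type coupling with acid 24 under O2, with DMAP and molecular sieves near room temperature, needs no carbonate base and retains the alkene geometry. It comes back to the route at enol ester 25.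

Step 8. The alkene migration is an equilibrium, and in a seven-membered ring the conjugated and the unconjugated enone lie close in energy, so conversion to 12 may stay incomplete and repeated recycling may be needed.

The fallback functionalises C2 before the alkene is moved and sets out from cycloadduct 10. Buffered hydrolysis (oxalic acid, wet THF, 0 °C) stops at cyclohept-3-enone 11, which is isolated. Deprotonation at the doubly activated C2 (LDA, THF, −78 °C) and trapping of the dienolate at its α-carbon with monomeric formaldehyde gives the 2-(hydroxymethyl)cyclohept-3-enone F8. DBU then moves the alkene into conjugation, now driven by formation of a trisubstituted enone. The fallback comes back to the route at Baylis–Hillman adduct 13, so step 9 is skipped as well.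

Further compounds
F1 | step 7 | geranyl 3-[(4-methoxybenzyl)oxy]propanoate | CC(C)=CCC/C(C)=C/COC(=O)CCOCc1ccc(OC)cc1
F2 | step 7 | (2S,3S)-3-ethenyl-2-{[(4-methoxybenzyl)oxy]methyl}-3,7-dimethyloct-6-enoic acid | C=C[C@](C)(CCC=C(C)C)[C@@H](COCc1ccc(OC)cc1)C(=O)O
F3 | step 7 | diazoketone of F2 (1-diazo-4-ethenyl-3-{[(4-methoxybenzyl)oxy]methyl}-4,8-dimethylnon-7-en-2-one, configuration as F2) | C=C[C@](C)(CCC=C(C)C)[C@@H](COCc1ccc(OC)cc1)C(=O)C=[N+]=[N-]
F4 | step 7 | homologated Weinreb amide (4-ethenyl-N-methoxy-3-{[(4-methoxybenzyl)oxy]methyl}-N,4,8-trimethylnon-7-enamide, configuration as F2) | C=C[C@](C)(CCC=C(C)C)[C@@H](COCc1ccc(OC)cc1)CC(=O)N(C)OC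
F5 | step 7 | allyl ketone (7-ethenyl-6-{[(4-methoxybenzyl)oxy]methyl}-7,11-dimethyldodeca-1,10-dien-4-one, configuration as F2) | C=C[C@](C)(CCC=C(C)C)[C@@H](COCc1ccc(OC)cc1)CC(=O)CC=C
F6 | step 17 | (E)-alkenyl pinacol boronate at C6 (Bpin in place of iodine in 23) | CC(=O)C[C@@H]1C(=O)C(CO[Si](C)(C)C(C)(C)C)=CC[C@](C)(C/C=C/C(C)(C)O)[C@H]1/C=C/B2OC(C)(C)C(C)(C)O2
F7 | step 17 | potassium (E)-alkenyltrifluoroborate at C6 | CC(=O)C[C@@H]1C(=O)C(CO[Si](C)(C)C(C)(C)C)=CC[C@](C)(C/C=C/C(C)(C)O)[C@H]1/C=C/[B-](F)(F)F.[K+]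
F8 | step 8 | (5S,6S)-2-(hydroxymethyl)-6-{[(4-methoxybenzyl)oxy]methyl}-5-methyl-5-(4-methylpent-3-en-1-yl)cyclohept-3-en-1-one, epimers at C2 | C1C(=O)C(CO)C=C[C@](C)(CCC=C(C)C)[C@H]1COCc2ccc(OC)cc2
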